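**Retrosynthetic overview**

1. Vismiaphenone D 22 comes from ketone 21 by MOM removal, 21 from carbinol 20 by oxidation, and 20 from aryllithium 19 plus aldehyde 18; this last C–C bond joins C1 of ring A to the purchased ring B.
2. Arene 16, the source of 19, comes from phenol 14 by exchanging the silyl ether for MOM ethers; its only ring hydrogen lies between the two OMOM groups.
3. Ring A is the only ring built. It is cut at C2–C3 and C4–C5 into cyclobutenone 5 and ynol ether 9. The strategy rests on the fully substituted ring A, where oxygen (C2–OH, C4–OMe, C6–OH) alternates with carbon (C1 aroyl, C3 and C5 prenyl) and the C4 oxygen differs from those at C2 and C6.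
4. Cyclobutenone 5 comes from siloxyalkyne 4 and ketene, and 4 from ester 1; ynol ether 9 comes from chloroacetal 6 and prenyl bromide 7.

Key step: step 4

Assumption: ring A is numbered from the aroyl-bearing carbon (C1); prenyl means 3-methylbut-2-enyl; ketene gas is taken from a laboratory ketene generator (pyrolysis of acetone).

**Route**

Step 1
Reactants: 1 ethyl 4-methylpent-3-enoate
Product: 4 triisopropyl[(5-methylhex-4-en-1-yn-1-yl)oxy]silane, via dibromoketone enolate 2 (not isolated), via lithium ynolate 3 (not isolated)
Conditions: CH2Br2, LiTMP (lithium 2,2,6,6-tetramethylpiperidide), THF, −78 °C; add 1; LiN(SiMe3)2, −78 °C; n-BuLi, −78 °C → rt; TIPSCl, −78 → 0 °C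
Reagents that add atoms: dibromomethane, BrCBr; triisopropylsilyl chloride (TIPSCl), CC(C)[Si](Cl)(C(C)C)C(C)C
Why: Kowalski ester homologation, in which LiCHBr2 acylation, deprotonation to enolate 2, Br–Li exchange and 1,2-shift with loss of LiBr should give ynolate 3, which the bulky chlorosilane captures on oxygen; adding 1 to the preformed carbenoid at −78 °C should keep α-deprotonation of the β,γ-unsaturated ester in check.

Step 2
Reactants: 4 triisopropyl[(5-methylhex-4-en-1-yn-1-yl)oxy]silane
Product: 5 2-(3-methylbut-2-enyl)-3-(triisopropylsilyloxy)cyclobut-2-en-1-one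
Conditions: ketene (gas, excess, from acetone pyrolysis), CH2Cl2, 0 °C → rt
Reagents that add atoms: ketene, C=C=O
Why: Thermal [2+2] cycloaddition of ketene with an electron-rich siloxyalkyne, in which the nucleophilic prenyl-bearing alkyne carbon bonds to the ketene carbonyl carbon, so the prenyl group should end up at C2 and the siloxy group at C3 of the cyclobutenone.

Step 3
Reactants: 6 chloroacetaldehyde dimethyl acetal; 7 prenyl bromide
Product: 9 1-methoxy-5-methylhex-4-en-1-yne, via sodium methoxyacetylide 8 (not isolated)
Conditions: NaNH2 (3.0 equiv), liq. NH3, −40 °C; then 7, −50 → −33 °C; evaporate NH3, cold aq. NH4Cl/pentane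
Reagents that add atoms: none
Why: Double elimination and deprotonation of the chloroacetal by NaNH2 should give acetylide 8, which is alkylated by SN2 attack at the primary carbon of the allylic bromide; exactly three equivalents of amide leave no strong base to isomerize the skipped enyne.

Step 4
Reactants: 5 2-(3-methylbut-2-enyl)-3-(triisopropylsilyloxy)cyclobut-2-en-1-one; 9 1-methoxy-5-methylhex-4-en-1-yne
Product: 14 3-methoxy-2,4-bis(3-methylbut-2-enyl)-5-(triisopropylsilyloxy)phenol, via vinylketene 10 (not isolated), via vinylcyclobutenone 11 (not isolated), via dienylketene 12 (not isolated), via cyclohexadienone 13 (not isolated)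
Conditions: 9 (2 equiv), degassed toluene, sealed tube, 110–130 °C
Reagents that add atoms: none
Why: Proposed new method: heating should open 5 by conrotatory four-electron electrocyclic cleavage to vinylketene 10, whose ketene carbon is attacked by the nucleophilic prenyl-bearing carbon of ynol ether 9 in a regiospecific [2+2] cycloaddition to give 4-vinylcyclobutenone 11; this reopens to dienylketene 12, which closes ring A by six-electron disrotatory electrocyclization (re-forming the C1–C2 bond, so that the net new bonds are C2–C3 and C4–C5) to cyclohexadienone 13 and aromatizes by tautomerization to 14. The closest known reaction type is the Danheiser benzannulation of alkyl- and aryl-substituted cyclobutenones with alkoxy- and siloxyalkynes, together with the ketene–siloxyalkyne [2+2] used in step 2; what is untested is a 3-siloxycyclobutenone, a vinylogous silyl ester, as the vinylketene source. Its donor group should raise the barrier of the first ring opening without blocking it, which is why 110–130 °C is proposed in place of the usual 80 °C, and 9 should tolerate this because a methyl ynol ether has no β-hydrogen for retro-ene loss of an alkene. No stereocentre is formed: the quaternary carbon of 11 is racemic and becomes sp2 in 12. The one selectivity needed is regiochemical, the methoxy-bearing carbon must end up between the two prenyl-bearing carbons, and it is secured by the polarization of the ynol ether, whose oxygen-bearing carbon bonds to the ketene α-carbon. An excess of 9 should keep 10 from dimerizing or acylating the phenol product, and the reaction is an isomerizing addition that releases no by-product.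

Step 5
Reactants: 14 3-methoxy-2,4-bis(3-methylbut-2-enyl)-5-(triisopropylsilyloxy)phenol
Product: 15 5-methoxy-4,6-bis(3-methylbut-2-enyl)benzene-1,3-diol
Conditions: Bu4NF, AcOH, THF, 0 °C
Reagents that add atoms: none
Why: Fluoride cleavage of the aryl silyl ether driven by Si–F bond formation, buffered with acetic acid so that the electron-rich resorcinol is not held as an oxidation-prone phenoxide.

Step 6
Reactants: 15 5-methoxy-4,6-bis(3-methylbut-2-enyl)benzene-1,3-diol
Product: 16 3-methoxy-1,5-bis(methoxymethoxy)-2,4-bis(3-methylbut-2-enyl)benzene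
Conditions: MOMCl, i-Pr2NEt, CH2Cl2, 0 °C → rt
Reagents that add atoms: chloromethyl methyl ether (MOMCl), COCCl
Why: O-alkylation of both phenols by the hard electrophile MOMCl installs two acetal groups that later direct the metalation.

Step 7
Reactants: 17 4-hydroxybenzaldehyde
Product: 18 4-(methoxymethoxy)benzaldehyde
Conditions: MOMCl, i-Pr2NEt, CH2Cl2, 0 °C → rt
Reagents that add atoms: chloromethyl methyl ether (MOMCl), COCCl
Why: Routine MOM etherification of an acidic phenol, which removes the acidic proton that would quench the aryllithium in step 8.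

Step 8
Reactants: 16 3-methoxy-1,5-bis(methoxymethoxy)-2,4-bis(3-methylbut-2-enyl)benzene; 18 4-(methoxymethoxy)benzaldehyde
Product: 20 [4-methoxy-2,6-bis(methoxymethoxy)-3,5-bis(3-methylbut-2-enyl)phenyl][4-(methoxymethoxy)phenyl]methanol (racemic), via aryllithium 19 (not isolated)
Conditions: n-BuLi, THF, 0 °C; then 18, −78 → 0 °C; aq. NH4Cl
Reagents that add atoms: none
Why: Directed ortho-metalation at the only ring hydrogen, which is flanked by two coordinating OMOM groups, followed by 1,2-addition of 19 to the non-enolizable aldehyde; the carbinol stereocentre forms racemic and is removed in step 9.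

Step 9
Reactants: 20 [4-methoxy-2,6-bis(methoxymethoxy)-3,5-bis(3-methylbut-2-enyl)phenyl][4-(methoxymethoxy)phenyl]methanol
Product: 21 [4-methoxy-2,6-bis(methoxymethoxy)-3,5-bis(3-methylbut-2-enyl)phenyl][4-(methoxymethoxy)phenyl]methanone
Conditions: Dess–Martin periodinane, NaHCO3, CH2Cl2, 0 °C → rt
Reagents that add atoms: none
Why: Dess–Martin oxidation of a secondary diarylcarbinol under buffered conditions that should leave the prenyl alkenes and MOM acetals untouched.

Step 10
Reactants: 21 [4-methoxy-2,6-bis(methoxymethoxy)-3,5-bis(3-methylbut-2-enyl)phenyl][4-(methoxymethoxy)phenyl]methanone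
Product: 22 Vismiaphenone D, [2,6-dihydroxy-4-methoxy-3,5-bis(3-methylbut-2-enyl)phenyl](4-hydroxyphenyl)methanone
Conditions: HCl (3 M aq.), MeOH, rt → 40 °C, stopped at full conversion
Reagents that add atoms: none
Why: Acid-catalysed transacetalization of the three aryl MOM ethers to methanol (the two flanking the ketone are activated by the carbonyl), run dilute and only to completion so that the prenyl groups do not cyclize onto the freed ortho-hydroxyls.

**Compound list**

1 | ethyl 4-methylpent-3-enoate | CCOC(=O)CC=C(C)C | starting material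
2 | lithium 1,1-dibromo-5-methylhexa-1,4-dien-2-olate | [Li]OC(CC=C(C)C)=C(Br)Br | intermediate (not isolated)
3 | lithium 5-methylhex-4-en-1-yn-1-olate | [Li]OC#CCC=C(C)C | intermediate (not isolated)
4 | triisopropyl[(5-methylhex-4-en-1-yn-1-yl)oxy]silane | CC(C)=CCC#CO[Si](C(C)C)(C(C)C)C(C)C | intermediate
5 | 2-(3-methylbut-2-enyl)-3-(triisopropylsilyloxy)cyclobut-2-en-1-one | O=C1CC(O[Si](C(C)C)(C(C)C)C(C)C)=C1CC=C(C)C | intermediate
6 | chloroacetaldehyde dimethyl acetal (2-chloro-1,1-dimethoxyethane) | COC(CCl)OC | starting material
7 | prenyl bromide (1-bromo-3-methylbut-2-ene) | CC(C)=CCBr | starting material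
8 | sodium methoxyacetylide | [Na]C#COC | intermediate (not isolated)
9 | 1-methoxy-5-methylhex-4-en-1-yne | COC#CCC=C(C)C | intermediate
10 | 2-(3-methylbut-2-enyl)-3-(triisopropylsilyloxy)buta-1,3-dien-1-one | O=C=C(CC=C(C)C)C(=C)O[Si](C(C)C)(C(C)C)C(C)C | intermediate (not isolated)
11 | 3-methoxy-2,4-bis(3-methylbut-2-enyl)-4-[1-(triisopropylsilyloxy)ethenyl]cyclobut-2-en-1-one (racemic) | COC1=C(CC=C(C)C)C(=O)C1(CC=C(C)C)C(=C)O[Si](C(C)C)(C(C)C)C(C)C | intermediate (not isolated)
12 | (3E)-3-methoxy-2,4-bis(3-methylbut-2-enyl)-5-(triisopropylsilyloxy)hexa-1,3,5-trien-1-one (ketenyl and siloxyvinyl groups cis) | O=C=C(CC=C(C)C)/C(OC)=C(CC=C(C)C)\C(=C)O[Si](C(C)C)(C(C)C)C(C)C | intermediate (not isolated)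
13 | 3-methoxy-2,4-bis(3-methylbut-2-enyl)-5-(triisopropylsilyloxy)cyclohexa-2,4-dien-1-one | O=C1CC(O[Si](C(C)C)(C(C)C)C(C)C)=C(CC=C(C)C)C(OC)=C1CC=C(C)C | intermediate (not isolated)
14 | 3-methoxy-2,4-bis(3-methylbut-2-enyl)-5-(triisopropylsilyloxy)phenol | COc1c(CC=C(C)C)c(O)cc(O[Si](C(C)C)(C(C)C)C(C)C)c1CC=C(C)C | intermediate
15 | 5-methoxy-4,6-bis(3-methylbut-2-enyl)benzene-1,3-diol | COc1c(CC=C(C)C)c(O)cc(O)c1CC=C(C)C | intermediate
16 | 3-methoxy-1,5-bis(methoxymethoxy)-2,4-bis(3-methylbut-2-enyl)benzene | COCOc1cc(OCOC)c(CC=C(C)C)c(OC)c1CC=C(C)C | intermediate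
17 | 4-hydroxybenzaldehyde | O=Cc1ccc(O)cc1 | starting material
18 | 4-(methoxymethoxy)benzaldehyde | COCOc1ccc(C=O)cc1 | intermediate
19 | [4-methoxy-2,6-bis(methoxymethoxy)-3,5-bis(3-methylbut-2-enyl)phenyl]lithium | [Li]c1c(OCOC)c(CC=C(C)C)c(OC)c(CC=C(C)C)c1OCOC | intermediate (not isolated)
20 | [4-methoxy-2,6-bis(methoxymethoxy)-3,5-bis(3-methylbut-2-enyl)phenyl][4-(methoxymethoxy)phenyl]methanol (racemic) | COCOc1ccc(C(O)c2c(OCOC)c(CC=C(C)C)c(OC)c(CC=C(C)C)c2OCOC)cc1 | intermediate
21 | [4-methoxy-2,6-bis(methoxymethoxy)-3,5-bis(3-methylbut-2-enyl)phenyl][4-(methoxymethoxy)phenyl]methanone | COCOc1ccc(C(=O)c2c(OCOC)c(CC=C(C)C)c(OC)c(CC=C(C)C)c2OCOC)cc1 | intermediate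
22 | Vismiaphenone D, [2,6-dihydroxy-4-methoxy-3,5-bis(3-methylbut-2-enyl)phenyl](4-hydroxyphenyl)methanone | COc1c(CC=C(C)C)c(O)c(C(=O)c2ccc(O)cc2)c(O)c1CC=C(C)C | target

**Count and risks**

Total step count: 10. Longest linear sequence: 8 steps (steps 1, 2, 4, 5, 6, 8, 9, 10).

Steps most likely to fail:

1. Step 4 (bears the label). The vinylogous-ester stabilization of 5 may hold the ring closed until temperatures at which the vinylketene dimerizes or acylates the phenol product, so that ring opening and alkyne capture do not mesh. The fallback takes ring A from a preformed phloroglucinol and uses only known chemistry; it sets out from prenyl bromide 7 and comes back at carbinol 20. Commercial 2,4,6-trihydroxybenzaldehyde would be methylated at its non-chelated 4-hydroxyl (Me2SO4, K2CO3, acetone) to 2,6-dihydroxy-4-methoxybenzaldehyde F1. Phenoxide C-alkylation at the two free ring positions with 7 (aq. KOH, 0 °C) would give 2,6-dihydroxy-4-methoxy-3,5-bis(3-methylbut-2-enyl)benzaldehyde F2. Protection (NaH, MOMCl, DMF) would give 4-methoxy-2,6-bis(methoxymethoxy)-3,5-bis(3-methylbut-2-enyl)benzaldehyde F3. Addition of [4-(methoxymethoxy)phenyl]magnesium bromide F4 (from 1-bromo-4-(methoxymethoxy)benzene and Mg in THF) would deliver 20, after which steps 9 and 10 follow unchanged.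

2. Step 3. The skipped enyne may isomerize under residual amide base, prenyl bromide may be consumed by ammonolysis or SN2' attack, and the volatile ynol ether may be lost on isolation. The fallback avoids amide bases and ammonia; it sets out from 7 and comes back at 9. Trichloroethylene and KOMe (from KH and MeOH, THF) would give (E)-1,2-dichloro-1-methoxyethene F5. Two equivalents of n-BuLi (THF, −78 → −40 °C) would convert it by elimination and Cl–Li exchange into lithium methoxyacetylide F6, which would be alkylated with 7 in THF/DMPU to give 9.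

3. Step 1. Deprotonation of the doubly activated α-CH2 of the β,γ-unsaturated ester may outrun carbonyl addition of LiCHBr2, returning isomerized ester. The fallback reaches the ynolate by oxidation of an acetylide; it sets out from 7 and comes back at ynolate 3. CuCl-catalysed coupling of 7 with HC≡CMgBr (THF) would give 5-methylhex-4-en-1-yne F7. Deprotonation with LiN(SiMe3)2 would give lithium 5-methylhex-4-en-1-yn-1-ide F8, and oxidation with t-BuOOLi (THF, −78 → 0 °C) would give 3, which is silylated on oxygen to 4 as in step 1.

**Further compounds**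

F1 | step 4 | 2,6-dihydroxy-4-methoxybenzaldehyde | COc1cc(O)c(C=O)c(O)c1
F2 | step 4 | 2,6-dihydroxy-4-methoxy-3,5-bis(3-methylbut-2-enyl)benzaldehyde | COc1c(CC=C(C)C)c(O)c(C=O)c(O)c1CC=C(C)C
F3 | step 4 | 4-methoxy-2,6-bis(methoxymethoxy)-3,5-bis(3-methylbut-2-enyl)benzaldehyde | COCOc1c(C=O)c(OCOC)c(CC=C(C)C)c(OC)c1CC=C(C)C
F4 | step 4 | [4-(methoxymethoxy)phenyl]magnesium bromide | COCOc1ccc([Mg]Br)cc1
F5 | step 3 | (E)-1,2-dichloro-1-methoxyethene | CO/C(Cl)=C\Cl
F6 | step 3 | lithium methoxyacetylide | [Li]C#COC
F7 | step 1 | 5-methylhex-4-en-1-yne | C#CCC=C(C)C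
F8 | step 1 | lithium 5-methylhex-4-en-1-yn-1-ide | [Li]C#CCC=C(C)C
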